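**Strategy**

The route rests on breaking the aryl ether bond O1–C8a, so that the pyran ring (ring B) is closed last, on an unprotected open-chain phenol carrying the C2 tertiary alcohol. The key step exploits the para relationship between O1 on C8a and the C6 hydroxyl of the benzene ring (ring A), a hydroquinone monoether: PhI(OAc)2 turns the para C–H carbon C8a into an electrophile, the C2 hydroxyl closes ring B there, and ascorbic acid returns the over-oxidised ketal to the chromanol, all in one flask with C2 untouched. The precursor is built in five steps from (R)-linalool (C2), 3-bromo-5-methylphenol and (R)-citronellyl bromide (C8'); C4' is set by iridium-catalysed hydrogenation.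

Key step: step 6

Assumption: commercial (R)-(−)-linalool and (R)-(−)-citronellyl bromide are taken as enantiomerically pure, and the enantiomer of the phosphinooxazoline ligand in step 3 is chosen to give the 2S alcohol (the sense is checked in a test run).

**Route**

Step 1
Reactants: 1 (R)-(−)-linalool
Product: 2 (2E,6R)-2,6-dimethylocta-2,7-diene-1,6-diol
Conditions: SeO2 (0.4 equiv), t-BuOOH (3 equiv), salicylic acid (0.1 equiv), CH2Cl2, rt
Reagents that add atoms: tert-butyl hydroperoxide, CC(C)(C)OO (terminal oxidant, oxygen delivered through selenium dioxide, O=[Se]=O)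
Why: Riley-type allylic oxidation with catalytic SeO2 and t-BuOOH proceeds by an ene reaction and a [2,3]-sigmatropic shift at the more electron-rich trisubstituted alkene and oxidises the methyl group trans to the chain, so the E allylic alcohol should form while the vinyl carbinol and its stereocenter (future C2) are untouched.

Step 2
Reactants: 2 (2E,6R)-2,6-dimethylocta-2,7-diene-1,6-diol; 3 3-bromo-5-methylphenol
Product: 5 (2E,6R)-8-(3-hydroxy-5-methylphenyl)-2,6-dimethyloct-2-ene-1,6-diol, via alkylborane 4 (not isolated)
Conditions: 9-BBN-H (2.3 equiv), THF, 0 °C to rt; then 3, Pd(dppf)Cl2 (5 mol%), K3PO4 (4 equiv), DMF/H2O, 60 °C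
Reagents that add atoms: none
Why: 9-BBN-H esterifies the primary hydroxyl and then hydroborates only the monosubstituted vinyl group at its terminal carbon, and the B-alkyl Suzuki–Miyaura coupling of alkylborane 4 with the bromophenol (present as its phenoxide) forms the future C4–C4a bond without touching the carbinol stereocenter.

Step 3
Reactants: 5 (2E,6R)-8-(3-hydroxy-5-methylphenyl)-2,6-dimethyloct-2-ene-1,6-diol
Product: 6 (2S,6R)-8-(3-hydroxy-5-methylphenyl)-2,6-dimethyloctane-1,6-diol
Conditions: H2 (50 bar), [Ir(cod)(tBu-PHOX)]BArF (1 mol%, enantiomer chosen for the 2S configuration of 6), CH2Cl2, rt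
Reagents that add atoms: none
Why: Iridium-catalysed asymmetric hydrogenation of the E-configured 2-methyl allylic alcohol with a chiral phosphinooxazoline ligand is catalyst-controlled, so the ligand selects the alkene face and sets the new methyl-bearing stereocenter (2S here, the future 4'R) independently of the remote C6 carbinol.

Step 4
Reactants: 6 (2S,6R)-8-(3-hydroxy-5-methylphenyl)-2,6-dimethyloctane-1,6-diol
Product: 7 (3R,7S)-8-bromo-1-(3-hydroxy-5-methylphenyl)-3,7-dimethyloctan-3-ol
Conditions: CBr4 (1.2 equiv), PPh3 (1.3 equiv), CH2Cl2, 0 °C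
Reagents that add atoms: carbon tetrabromide, BrC(Br)(Br)Br
Why: Appel bromination goes through an alkoxyphosphonium ion that bromide displaces in an SN2 step, which only the primary alcohol can undergo, so the phenol and the tertiary alcohol should be returned on work-up and the neighbouring stereocenter, not being the reacting carbon, keeps its configuration.

Step 5
Reactants: 7 (3R,7S)-8-bromo-1-(3-hydroxy-5-methylphenyl)-3,7-dimethyloctan-3-ol; 8 (R)-citronellyl bromide [(6R)-8-bromo-2,6-dimethyloct-2-ene]
Product: 10 (3R,7R,11S)-1-(3-hydroxy-5-methylphenyl)-3,7,11,15-tetramethylhexadec-14-en-3-ol, via Grignard reagent 9 (not isolated)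
Conditions: 8 (3.5 equiv), Mg turnings, THF, rt; then 7, Li2CuCl4 (5 mol%), NMP (4 equiv), THF, 0 °C to rt
Reagents that add atoms: none
Why: In this copper-catalysed Kochi-type alkyl–alkyl coupling two equivalents of Grignard reagent 9 deprotonate the phenol and the tertiary alcohol and the remainder displaces the primary bromide to form the C5'–C6' bond, bringing in the C8' stereocenter from 8 with no stereocenter at a reacting carbon.

Step 6
Reactants: 10 (3R,7R,11S)-1-(3-hydroxy-5-methylphenyl)-3,7,11,15-tetramethylhexadec-14-en-3-ol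
Product: 12 (2R)-2,8-dimethyl-2-[(4R,8S)-4,8,12-trimethyltridec-11-en-1-yl]-3,4-dihydro-2H-chromen-6-ol, via methoxy ketal 11 (not isolated)
Conditions: PhI(OAc)2 (2.2 equiv), MeOH (10 equiv), MeCN, 0 °C, slow addition of 10; then L-ascorbic acid (3 equiv), AcOH/H2O, rt
Reagents that add atoms: none
Why: Ligand exchange of the phenol at trivalent iodine and loss of PhI turn ring A into a phenoxenium-type electrophile, the C2 tertiary hydroxyl adds to the para C–H carbon C8a, and tautomerisation gives the chroman-6-ol, which is 12 itself. Because this hydroquinone monoether is oxidised faster than phenol 10, the second equivalent of PhI(OAc)2 is spent on purpose to carry it on to the chromanoxylium ion, trapped by methanol as ketal 11, and mild acid with ascorbic acid then re-ionises 11 by loss of the exocyclic methoxy group and reduces the cation back to 12. The closest known reaction types are the PhI(OAc)2/alcohol oxidation of para-unsubstituted phenols to para-quinone monoketals and the ascorbic acid reduction of 8a-alkoxytocopherones to tocopherols. Ring B is closed in a 6-exo-trig mode, the oxygen attacking C8a of the dienone π-system through a six-membered transition state. No stereocenter is created in 12: the C2–O bond is never broken, so the linalool-derived configuration is kept, and the transient C8a center of 11 is erased on rearomatisation. The step needs attack at para C8a and not at ortho C5, which the larger para coefficient of the phenoxenium ion and the shielding of C5 by the iodine-bearing oxygen should secure, and it needs the remote trisubstituted alkene to survive, which is expected because PhI(OAc)2 without Lewis acid activation oxidises a phenol far faster than an isolated alkene.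

**Compound list**

1 | (R)-(−)-linalool, (3R)-3,7-dimethylocta-1,6-dien-3-ol | C=C[C@](C)(O)CCC=C(C)C | starting material
2 | (2E,6R)-2,6-dimethylocta-2,7-diene-1,6-diol | C=C[C@](C)(O)CC/C=C(\C)CO | intermediate
3 | 3-bromo-5-methylphenol | Cc1cc(O)cc(Br)c1 | starting material
4 | B-alkyl-9-BBN adduct of 2 at the former vinyl terminus, primary hydroxyl carried as its 9-BBN borinate (not isolated) | B1(C2CCCC1CCC2)CC[C@](C)(O)CC/C=C(\C)COB1C2CCCC1CCC2 | intermediate
5 | (2E,6R)-8-(3-hydroxy-5-methylphenyl)-2,6-dimethyloct-2-ene-1,6-diol | Cc1cc(O)cc(CC[C@](C)(O)CC/C=C(\C)CO)c1 | intermediate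
6 | (2S,6R)-8-(3-hydroxy-5-methylphenyl)-2,6-dimethyloctane-1,6-diol | Cc1cc(O)cc(CC[C@](C)(O)CCC[C@H](C)CO)c1 | intermediate
7 | (3R,7S)-8-bromo-1-(3-hydroxy-5-methylphenyl)-3,7-dimethyloctan-3-ol | Cc1cc(O)cc(CC[C@](C)(O)CCC[C@H](C)CBr)c1 | intermediate
8 | (R)-citronellyl bromide, (6R)-8-bromo-2,6-dimethyloct-2-ene | BrCC[C@H](C)CCC=C(C)C | starting material
9 | (R)-citronellylmagnesium bromide (not isolated) | Br[Mg]CC[C@H](C)CCC=C(C)C | intermediate
10 | (3R,7R,11S)-1-(3-hydroxy-5-methylphenyl)-3,7,11,15-tetramethylhexadec-14-en-3-ol | Cc1cc(O)cc(CC[C@](C)(O)CCC[C@H](C)CCC[C@H](C)CCC=C(C)C)c1 | intermediate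
11 | (2R)-8a-methoxy-2,8-dimethyl-2-[(4R,8S)-4,8,12-trimethyltridec-11-en-1-yl]-2,3,4,8a-tetrahydro-6H-chromen-6-one, both C8a epimers (not isolated) | CC(C)=CCC[C@@H](C)CCC[C@@H](C)CCC[C@]1(C)CCC2=CC(=O)C=C(C)C2(OC)O1 | intermediate
12 | (2R)-2,8-dimethyl-2-[(4R,8S)-4,8,12-trimethyltridec-11-en-1-yl]-3,4-dihydro-2H-chromen-6-ol | CC(C)=CCC[C@@H](C)CCC[C@@H](C)CCC[C@]1(C)CCc2cc(O)cc(C)c2O1 | target

**Summary**

Total step count: 6. Longest linear sequence: 6 steps (1 to 12 through steps 1–6); 3 and 8 are bought and enter in steps 2 and 5.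

**Steps most likely to fail**

1. Step 6 (key step). What may go wrong: the oxidised ring is captured by methanol or acetate and not by the tethered alcohol, attack occurs at the ortho carbon C5, or the ketal opens to the quinone, so that the reduction returns uncyclised material. The fallback sets out from 10 and comes back at 12. Teuber oxidation of 10 with Fremy's salt, (KSO3)2NO, in buffered aqueous acetone should give 2-[(3R,7R,11S)-3-hydroxy-3,7,11,15-tetramethylhexadec-14-en-1-yl]-6-methylcyclohexa-2,5-diene-1,4-dione F1, in which the C8a oxygen is already in place as a carbonyl. Na2S2O4 in a two-phase system reduces it to 2-[(3R,7R,11S)-3-hydroxy-3,7,11,15-tetramethylhexadec-14-en-1-yl]-6-methylbenzene-1,4-diol F2. Acid (p-TsOH, toluene, 60 °C) then closes ring B to 12. This is the tocopherolquinone-to-tocopherol ring closure, documented in the tocopherol series to retain the configuration of the carbinol carbon, which points to closure at the aryl carbon.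

2. Step 3. What may go wrong: poor facial selectivity in the hydrogenation (the C2 epimer could not be removed downstream) or inhibition of the cationic iridium catalyst by the free phenol. The fallback sets out from 5 and comes back at 6. MnO2 in CH2Cl2 oxidises the allylic alcohol to (2E,6R)-6-hydroxy-8-(3-hydroxy-5-methylphenyl)-2,6-dimethyloct-2-enal F3. Pinnick oxidation (NaClO2, NaH2PO4, 2-methyl-2-butene, t-BuOH/H2O) gives (2E,6R)-6-hydroxy-8-(3-hydroxy-5-methylphenyl)-2,6-dimethyloct-2-enoic acid F4. Hydrogenation with Ru(OAc)2[(S)-H8-BINAP] and H2 in MeOH, in which the carboxylate binds ruthenium and the substrate is a close analogue of tiglic acid, should give (2S,6R)-6-hydroxy-8-(3-hydroxy-5-methylphenyl)-2,6-dimethyloctanoic acid F5. LiAlH4 in THF reduces F5 to 6.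

3. Step 5. What may go wrong: slow substitution at the β-branched primary bromide in the presence of two magnesium alkoxides, with homocoupling and reduction of the Grignard reagent using it up. The fallback sets out from 7 and comes back at 10. Heating 7 with PPh3 in MeCN gives [(2S,6R)-6-hydroxy-8-(3-hydroxy-5-methylphenyl)-2,6-dimethyloctyl]triphenylphosphonium bromide F6. Deprotonation with NaHMDS (3.1 equiv, THF, −78 °C) and Wittig reaction with commercial (R)-citronellal, O=CC[C@H](C)CCC=C(C)C, should give (3R,7S,8Z,11R)-1-(3-hydroxy-5-methylphenyl)-3,7,11,15-tetramethylhexadeca-8,14-dien-3-ol F7. Diimide (2-nitrobenzenesulfonylhydrazide, Et3N, CH2Cl2, rt) reduces the disubstituted alkene in preference to the trisubstituted one and gives 10.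

**Further compounds**

F1 | step 6 | 2-[(3R,7R,11S)-3-hydroxy-3,7,11,15-tetramethylhexadec-14-en-1-yl]-6-methylcyclohexa-2,5-diene-1,4-dione | CC(C)=CCC[C@@H](C)CCC[C@@H](C)CCC[C@@](C)(O)CCC1=CC(=O)C=C(C)C1=O
F2 | step 6 | 2-[(3R,7R,11S)-3-hydroxy-3,7,11,15-tetramethylhexadec-14-en-1-yl]-6-methylbenzene-1,4-diol | CC(C)=CCC[C@@H](C)CCC[C@@H](C)CCC[C@@](C)(O)CCc1cc(O)cc(C)c1O
F3 | step 3 | (2E,6R)-6-hydroxy-8-(3-hydroxy-5-methylphenyl)-2,6-dimethyloct-2-enal | Cc1cc(O)cc(CC[C@](C)(O)CC/C=C(\C)C=O)c1
F4 | step 3 | (2E,6R)-6-hydroxy-8-(3-hydroxy-5-methylphenyl)-2,6-dimethyloct-2-enoic acid | Cc1cc(O)cc(CC[C@](C)(O)CC/C=C(\C)C(=O)O)c1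
F5 | step 3 | (2S,6R)-6-hydroxy-8-(3-hydroxy-5-methylphenyl)-2,6-dimethyloctanoic acid | Cc1cc(O)cc(CC[C@](C)(O)CCC[C@H](C)C(=O)O)c1
F6 | step 5 | [(2S,6R)-6-hydroxy-8-(3-hydroxy-5-methylphenyl)-2,6-dimethyloctyl]triphenylphosphonium bromide | Cc1cc(O)cc(CC[C@](C)(O)CCC[C@H](C)C[P+](c2ccccc2)(c2ccccc2)c2ccccc2)c1.[Br-]
F7 | step 5 | (3R,7S,8Z,11R)-1-(3-hydroxy-5-methylphenyl)-3,7,11,15-tetramethylhexadeca-8,14-dien-3-ol | Cc1cc(O)cc(CC[C@](C)(O)CCC[C@H](C)/C=C\C[C@H](C)CCC=C(C)C)c1
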